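The amounts of product in the alpha and gamma runs were what I looked at first when you asked me for a quick number on Tuesday's and Monday's flasks.

the same everywhere: free catalyst 0.52 mM

| flask | solid substrate | temperature | remark | time |
|---|---|---|---|---|
| alpha | 17 mM | 0 °C | run made earlier |  |
| gamma | 39 mM | 22 °C | run made earlier |  |
| Tuesday's | 26 mM |  | at −10 °C throughout | 60 h |
| Monday's | 26 mM |  | at −10 °C until 8.0 h, from then on at 30 °C | 15 h |

| run | time / h | product / % | solid substrate / % |
|---|---|---|---|
| alpha | 1.00 | 40 | 21 |
| alpha | 3.00 | 95 | 2 |
| alpha | 5.00 | 96 | 2 |
| alpha | 8.00 | 100 | 0 |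
| alpha | 12.0 | 101 | 3 |
| gamma | 0.333 | 12 | 76 |
| gamma | 1.00 | 44 | 47 |
| gamma | 1.50 | 66 | 21 |
| gamma | 2.50 | 97 | 2 |
| gamma | 4.00 | 99 | 0 |

(scatter of a reading: 2 percentage points)

- the winner by amount of product, in percent of the solid substrate charged; "neither" if no more than 2 percentage points parts them (Tuesday's / Monday's / neither)
- how much product is there at the end, in percent of the solid substrate charged: Tuesday's
- how much product is there at the end, in percent of the solid substrate charged: Monday's

In the gamma run the percentage of product climbed in a nearly straight line, so I took the rate as constant, zero order in solid substrate. Then d[product]/dt = r integrates to [product] = r·t, and the charge is used up at charge/r. I read r in the gamma run from 66% of 39 mM at 1.50 h, which gave 17.2 mM h⁻¹ at 22 °C. The alpha run's 40% of 17 mM at 1.00 h gave 6.80 mM h⁻¹ at 0 °C.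

Those readings differ by a factor of 2.53; the two runs differ in charge as well as in temperature, but a constant rate takes no account of the charge, so I set that factor against temperature. The step down to −10 °C is shorter than the step between the two runs, so I divided alpha's rate by that whole factor and used 2.69 mM h⁻¹ as a cautious estimate. Tuesday's charge over this rate gave 9.65 h. That is the clearing time, charge divided by steady rate, and it is shorter than Tuesday's 60 h.

On the same line, I put Monday's flask at 82.9% of its charge by 8.0 h. At 30 °C, warmer than the gamma run, I took gamma's rate for the remainder, which needed 0.259 h, far less than the warm period. My reckoning gave times, not yields. Your forecast said 100% for Tuesday's, 100% for Monday's and neither as the winner, on this ground: “This suggests reaction from a saturated solution, fed by the solid.”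

Tuesday's gave 98.2% and Monday's 98.0%, so the answer was neither.

    catalyst intermediate A → catalyst intermediate B (k = 34.0 h⁻¹, Ea = 72.0 kJ mol⁻¹)
    free catalyst + product → spent catalyst (k = 1.50 M⁻¹ h⁻¹, Ea = 46.0 kJ mol⁻¹)
    starting material + free catalyst → catalyst intermediate A (k = 1400 M⁻¹ h⁻¹, Ea = 41.0 kJ mol⁻¹)
    solid substrate ⇌ starting material, rate k4*(cs4 - [starting material]) while solid is left; crystals form when [starting material] > cs4 (solubility = 8.70 mM, k = 4.00 h⁻¹)
    catalyst intermediate B → free catalyst + product (k = 150 h⁻¹, Ea = 69.0 kJ mol⁻¹)
    (constants at −10 °C)

Monday's flask held 94.8% product at 8.00 h, a mean rate of 3.08 mM h⁻¹ and a clearing time of 8.44 h, shorter than my 9.65 h. For Monday's neighbour, charged with 100 mM, the same two stages give an estimated clearing time of 12.6 h, shorter than its 15 h. That neighbour nevertheless ended at 63.5% product, with 36% of its charge of solid substrate still there and spent catalyst at >99.9% of the catalyst charged.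

(The earlier runs and the new flask are calculated for substances that don't exist; the scatter is artificial.)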